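**Retrosynthetic overview**
1. The strategy rests on ring A. Its sulfated oxygen (ring A carbon 1), its two free hydroxyls (ring A carbons 3 and 5) and its bond to ring B (ring A carbon 6) map onto the 4-oxygen, the ring oxygen, the carbonyl oxygen and position 3 of a 3-aryl-4-hydroxy-6-methyl-2-pyranone. Only the future sulfate oxygen is a free hydroxyl there, so it can be tagged (allyl) before the other two exist as phenols.
2. Sulfate ⇐ free phenol on ring A carbon 1 ⇐ allyl ether; ring A ⇐ 4-allyloxy-3-aryl-6-methyl-2-pyranone by lactone opening and Claisen closure (new bond between ring A carbons 4 and 5).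
3. Bond from pyranone position 3 to ring B ⇐ aryllead arylation of triacetic acid lactone; bond between rings B and C ⇐ Ullmann homocoupling of iodinated tribenzylphloroglucinol.
4. Ring order: rings B and C come intact from phloroglucinol, the pyranone ring is bought, and ring A is the only ring built, last.

Key step: step 6

Remark 1: the target is taken to be wanted as the protonated hydrogen sulfate as drawn; the sulfate is carried as its sodium salt and protonated only at the end, cold, because aryl hydrogen sulfates hydrolyse under their own acidity.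
Remark 2: the axis between rings A and B carries four ortho oxygens between two unsymmetrical rings and may be a stereogenic axis; the SMILES gives no configuration, so no atropisomer control is attempted.

**Step 1**
Reactants: 1 phloroglucinol
Product: 2 1,3,5-tris(benzyloxy)benzene
Conditions: BnBr (3.3 equiv), K2CO3, DMF, rt
Reagents that add atoms: benzyl bromide, BrCc1ccccc1
Why: Williamson etherification of the three phenols; the C-benzylated by-products typical of phloroglucinol should be removed by crystallisation.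

**Step 2**
Reactants: 2 1,3,5-tris(benzyloxy)benzene
Product: 3 2-iodo-1,3,5-tris(benzyloxy)benzene
Conditions: NIS (1.0 equiv), MeCN, 0 °C to rt
Reagents that add atoms: N-iodosuccinimide, O=C1CCC(=O)N1I
Why: electrophilic aromatic iodination at one of three equivalent, triply oxygen-activated CH positions; the first iodine slows a second substitution.

**Step 3**
Reactants: 3 2-iodo-1,3,5-tris(benzyloxy)benzene (two molecules)
Product: 4 2,2',4,4',6,6'-hexakis(benzyloxy)-1,1'-biphenyl
Conditions: activated Cu bronze (excess), neat melt, 200 °C, Ar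
Reagents that add atoms: none
Why: Ullmann reductive homocoupling through an arylcopper intermediate, the classical entry to 2,2',6,6'-tetraalkoxybiphenyls; the main by-product expected, reduced arene 2, can be returned to step 2.

**Step 4**
Reactants: 4 2,2',4,4',6,6'-hexakis(benzyloxy)-1,1'-biphenyl; 5 4-hydroxy-6-methyl-2H-pyran-2-one (triacetic acid lactone)
Product: 7 3-[2,2',4,4',6,6'-hexakis(benzyloxy)biphenyl-3-yl]-4-hydroxy-6-methyl-2H-pyran-2-one, via aryllead triacetate 6 (not isolated)
Conditions: Pb(OAc)4 (0.8 equiv), CHCl3, rt, dark; then 5, pyridine (3 equiv), CHCl3, 60 °C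
Reagents that add atoms: none
Why: electrophilic plumbation at one of the four equivalent CH positions of 4 gives the aryllead triacetate (tetravalent lead), and Pinhey arylation then transfers the aryl group to position 3 of the vinylogous acid by ligand coupling on lead, as established for 4-hydroxycoumarins and cyclic β-dicarbonyl compounds and tolerant of two ortho substituents; Pb(OAc)4 is kept below one equivalent so that the second ring is not plumbated, and unreacted 4 is recovered.

**Step 5**
Reactants: 7 3-[2,2',4,4',6,6'-hexakis(benzyloxy)biphenyl-3-yl]-4-hydroxy-6-methyl-2H-pyran-2-one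
Product: 8 4-(allyloxy)-3-[2,2',4,4',6,6'-hexakis(benzyloxy)biphenyl-3-yl]-6-methyl-2H-pyran-2-one
Conditions: allyl bromide (1.5 equiv), K2CO3, DMF, rt
Reagents that add atoms: allyl bromide, C=CCBr
Why: Williamson-type O-alkylation of the vinylogous acid at its 4-oxygen, with position 3 blocked and shielded by the aryl group; the minor 2-allyloxy-4-pyranone isomer from alkylation at the carbonyl oxygen should be removed by chromatography.

**Step 6**
Reactants: 8 4-(allyloxy)-3-[2,2',4,4',6,6'-hexakis(benzyloxy)biphenyl-3-yl]-6-methyl-2H-pyran-2-one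
Product: 10 6-(allyloxy)-2',2'',4',4'',6',6''-hexakis(benzyloxy)-[1,1':3',1''-terphenyl]-2,4-diol, via ring-opened allyl keto ester 9 (not isolated)
Conditions: NaOCH2CH=CH2 (3 equiv, from NaH in allyl alcohol, 0 °C), allyl alcohol/1,4-dioxane, 90 °C; then 1 M HCl, 0 °C
Reagents that add atoms: none
Why: Allyloxide adds to the lactone carbonyl and the ring opens to the (E)-β-allyloxy enoate 9, whose methyl ketone arm is held cis to the ester by the double bond inherited from the pyranone; the terminal methyl enolate, present in small equilibrium concentration, attacks the ester carbon (Claisen condensation, forming the bond between carbons 4 and 5 of ring A) and the cyclohexenedione tautomerises to the arene. The closest known reaction type is the base-mediated recyclisation of 6-methyl-2-pyranones, and the Claisen cyclisation of 3,5-dioxohexanoates, to phloroglucinols. Ring A closes in a 6-(enolendo)-exo-trig mode and no stereocentre is formed. The step needs C-closure over O-closure: relactonisation through the more acidic internal methylene only returns 8 and is reversible, whereas the Claisen product is drained irreversibly as its aromatic phenoxide. It also needs the allyl tag to stay on the oxygen that becomes the sulfate site: the alkoxide is matched to the enol ether (allyloxide in allyl alcohol rather than methoxide), so any addition–elimination at the allyloxy-bearing ring carbon is degenerate, and the medium is kept dry so that the enol ether is not hydrolysed. The two ortho benzyloxy groups of ring B slow attack at the lactone carbonyl, hence the small alkoxide in excess and 90 °C.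

**Step 7**
Reactants: 10 6-(allyloxy)-2',2'',4',4'',6',6''-hexakis(benzyloxy)-[1,1':3',1''-terphenyl]-2,4-diol
Product: 11 2-(allyloxy)-2',2'',4,4',4'',6,6',6''-octakis(benzyloxy)-1,1':3',1''-terphenyl
Conditions: BnBr (2.5 equiv), K2CO3, DMF, rt to 50 °C
Reagents that add atoms: benzyl bromide, BrCc1ccccc1
Why: Williamson etherification of the two new phenols on carbons 3 and 5 of ring A; the allyl ether is inert to K2CO3.

**Step 8**
Reactants: 11 2-(allyloxy)-2',2'',4,4',4'',6,6',6''-octakis(benzyloxy)-1,1':3',1''-terphenyl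
Product: 12 2',2'',4,4',4'',6,6',6''-octakis(benzyloxy)-[1,1':3',1''-terphenyl]-2-ol
Conditions: Pd(PPh3)4 (5 mol %), morpholine (5 equiv), THF, rt
Reagents that add atoms: none
Why: Tsuji–Trost deallylation; zerovalent palladium ionises the aryl allyl ether to a π-allyl complex and the phenoxide, morpholine takes up the allyl group, and the eight benzyl ethers are untouched.

**Step 9**
Reactants: 12 2',2'',4,4',4'',6,6',6''-octakis(benzyloxy)-[1,1':3',1''-terphenyl]-2-ol
Product: 14 sodium 2',2'',4,4',4'',6,6',6''-octakis(benzyloxy)-[1,1':3',1''-terphenyl]-2-yl sulfate, via pyridinium aryl sulfate 13 (not isolated)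
Conditions: SO3·pyridine (5 equiv), pyridine, 50 °C; then aq NaHCO3; Sephadex LH-20
Reagents that add atoms: sulfur trioxide–pyridine complex, [O-]S(=O)(=O)[n+]1ccccc1; sodium hydrogen carbonate, [Na+].OC([O-])=O
Why: O-sulfation of the only free phenol by the SO3–pyridine complex, then cation exchange to the sodium salt so that no pyridine, an inhibitor of benzyl ether hydrogenolysis, reaches the last step.

**Step 10**
Reactants: 14 sodium 2',2'',4,4',4'',6,6',6''-octakis(benzyloxy)-[1,1':3',1''-terphenyl]-2-yl sulfate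
Product: 16 2',2'',4,4',4'',6,6',6''-octahydroxy-[1,1':3',1''-terphenyl]-2-yl hydrogen sulfate (the target), via target sodium salt 15 (not isolated)
Conditions: H2 (1 atm), Pd/C (10 wt %), THF/MeOH/H2O, rt; filter under Ar; then aq HCl (1.0 equiv), 0 °C; Sephadex LH-20 (MeOH); lyophilise
Reagents that add atoms: none
Why: hydrogenolysis over palladium cleaves all eight benzyl ethers while the aryl sulfate anion is stable to H2 at neutral pH; one equivalent of HCl then gives the hydrogen sulfate, and the gel is expected to hold the polyphenol while NaCl passes.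

**Compound list**
1 | phloroglucinol | Oc1cc(O)cc(O)c1 | starting material
2 | 1,3,5-tris(benzyloxy)benzene | c1ccccc1COc1cc(OCc2ccccc2)cc(OCc2ccccc2)c1 | intermediate
3 | 2-iodo-1,3,5-tris(benzyloxy)benzene | Ic1c(OCc2ccccc2)cc(OCc2ccccc2)cc1OCc1ccccc1 | intermediate
4 | 2,2',4,4',6,6'-hexakis(benzyloxy)-1,1'-biphenyl (rings B and C) | c1ccccc1COc1cc(OCc2ccccc2)cc(OCc2ccccc2)c1-c1c(OCc2ccccc2)cc(OCc2ccccc2)cc1OCc1ccccc1 | intermediate
5 | 4-hydroxy-6-methyl-2H-pyran-2-one (triacetic acid lactone) | CC1=CC(O)=CC(=O)O1 | starting material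
6 | [2,2',4,4',6,6'-hexakis(benzyloxy)biphenyl-3-yl]lead triacetate | CC(=O)O[Pb](OC(C)=O)(OC(C)=O)c1c(OCc2ccccc2)cc(OCc2ccccc2)c(-c2c(OCc3ccccc3)cc(OCc3ccccc3)cc2OCc2ccccc2)c1OCc1ccccc1 | intermediate (not isolated)
7 | 3-[2,2',4,4',6,6'-hexakis(benzyloxy)biphenyl-3-yl]-4-hydroxy-6-methyl-2H-pyran-2-one | CC1=CC(O)=C(c2c(OCc3ccccc3)cc(OCc3ccccc3)c(-c3c(OCc4ccccc4)cc(OCc4ccccc4)cc3OCc3ccccc3)c2OCc2ccccc2)C(=O)O1 | intermediate
8 | 4-(allyloxy)-3-[2,2',4,4',6,6'-hexakis(benzyloxy)biphenyl-3-yl]-6-methyl-2H-pyran-2-one (key-step precursor) | C=CCOC1=C(c2c(OCc3ccccc3)cc(OCc3ccccc3)c(-c3c(OCc4ccccc4)cc(OCc4ccccc4)cc3OCc3ccccc3)c2OCc2ccccc2)C(=O)OC(C)=C1 | intermediate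
9 | allyl (2E)-3-(allyloxy)-2-[2,2',4,4',6,6'-hexakis(benzyloxy)biphenyl-3-yl]-5-oxohex-2-enoate | C=CCOC(=O)/C(c1c(OCc2ccccc2)cc(OCc2ccccc2)c(-c2c(OCc3ccccc3)cc(OCc3ccccc3)cc2OCc2ccccc2)c1OCc1ccccc1)=C(/OCC=C)CC(C)=O | intermediate (not isolated)
10 | 6-(allyloxy)-2',2'',4',4'',6',6''-hexakis(benzyloxy)-[1,1':3',1''-terphenyl]-2,4-diol (key-step product; ring A as 1-allyl ether and 3,5-diol) | C=CCOc1cc(O)cc(O)c1-c1c(OCc2ccccc2)cc(OCc2ccccc2)c(-c2c(OCc3ccccc3)cc(OCc3ccccc3)cc2OCc2ccccc2)c1OCc1ccccc1 | intermediate
11 | 2-(allyloxy)-2',2'',4,4',4'',6,6',6''-octakis(benzyloxy)-1,1':3',1''-terphenyl | C=CCOc1cc(OCc2ccccc2)cc(OCc2ccccc2)c1-c1c(OCc2ccccc2)cc(OCc2ccccc2)c(-c2c(OCc3ccccc3)cc(OCc3ccccc3)cc2OCc2ccccc2)c1OCc1ccccc1 | intermediate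
12 | 2',2'',4,4',4'',6,6',6''-octakis(benzyloxy)-[1,1':3',1''-terphenyl]-2-ol | Oc1cc(OCc2ccccc2)cc(OCc2ccccc2)c1-c1c(OCc2ccccc2)cc(OCc2ccccc2)c(-c2c(OCc3ccccc3)cc(OCc3ccccc3)cc2OCc2ccccc2)c1OCc1ccccc1 | intermediate
13 | pyridinium 2',2'',4,4',4'',6,6',6''-octakis(benzyloxy)-[1,1':3',1''-terphenyl]-2-yl sulfate | [O-]S(=O)(=O)Oc1cc(OCc2ccccc2)cc(OCc2ccccc2)c1-c1c(OCc2ccccc2)cc(OCc2ccccc2)c(-c2c(OCc3ccccc3)cc(OCc3ccccc3)cc2OCc2ccccc2)c1OCc1ccccc1.c1cc[nH+]cc1 | intermediate (not isolated)
14 | sodium 2',2'',4,4',4'',6,6',6''-octakis(benzyloxy)-[1,1':3',1''-terphenyl]-2-yl sulfate | [Na+].[O-]S(=O)(=O)Oc1cc(OCc2ccccc2)cc(OCc2ccccc2)c1-c1c(OCc2ccccc2)cc(OCc2ccccc2)c(-c2c(OCc3ccccc3)cc(OCc3ccccc3)cc2OCc2ccccc2)c1OCc1ccccc1 | intermediate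
15 | sodium 2',2'',4,4',4'',6,6',6''-octahydroxy-[1,1':3',1''-terphenyl]-2-yl sulfate | [Na+].[O-]S(=O)(=O)Oc1cc(O)cc(O)c1-c1c(O)cc(O)c(-c2c(O)cc(O)cc2O)c1O | intermediate (not isolated)
16 | 2',2'',4,4',4'',6,6',6''-octahydroxy-[1,1':3',1''-terphenyl]-2-yl hydrogen sulfate (CNP0244954.0) | O=S(=O)(O)Oc1cc(O)cc(O)c1-c1c(O)cc(O)c(-c2c(O)cc(O)cc2O)c1O | target

**Total step count:** 10
**Longest linear sequence:** 10 steps (from phloroglucinol 1)

**Three steps most likely to fail**

Step 6 (key recyclisation). The lactone may open and reclose without C–C bond formation, because deprotonation falls on the internal methylene and the doubly ortho-substituted ring B shields the ester carbon; the enol ether tag may also be lost by hydrolysis. The fallback sets out from 4 and returns at 12. The aryllead triacetate 6 is generated from 4 as in step 4 and used to arylate commercial 3,5-bis(benzyloxy)phenol ortho to its hydroxyl (pyridine, CHCl3, 60 °C). This ligand coupling on lead is known for 3,5-disubstituted phenols and gives phenol 12 directly, since the hydroxyl that directs the arylation becomes the oxygen on carbon 1 of ring A. No compound outside the list is made on this path (F0).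

Step 4 (plumbation and Pinhey arylation). Plumbation may run on to the second ring, tetravalent lead may oxidise the electron-rich biaryl instead of substituting it, or the ligand coupling of the congested aryl group may be slow. The fallback sets out from 4 and returns at 7, building the pyranone on the aryl group instead of transferring the aryl group to the pyranone. NBS (0.8 equiv, CH2Cl2, −78 °C) should give 3-bromo-2,2',4,4',6,6'-hexakis(benzyloxy)-1,1'-biphenyl F1. Palladium-catalysed α-arylation with the Reformatsky reagent BrZnCH2CO2tBu (Pd(dba)2, P(tBu)3, THF, rt to 60 °C) should give tert-butyl 2-[2,2',4,4',6,6'-hexakis(benzyloxy)biphenyl-3-yl]acetate F2. Its lithium enolate (LiN(iPr)2, 2.2 equiv, THF, −78 °C) is acylated with diketene to tert-butyl 2-[2,2',4,4',6,6'-hexakis(benzyloxy)biphenyl-3-yl]-3,5-dioxohexanoate F3. Heating F3 in toluene at 110 °C expels tert-butanol via the acylketene, and the δ-enol closes the lactone to 7.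

Step 3 (Ullmann homocoupling). Hydrodeiodination back to 2 and thermal damage to the benzyl ethers may outpace coupling of this electron-rich, doubly ortho-substituted iodide. The fallback sets out from 3 and returns at 4, replacing reductive homocoupling on copper by a cross-coupling of a nucleophile with an electrophile. Iodine–magnesium exchange (iPrMgCl·LiCl, THF, −20 °C) and trapping with 2-isopropoxy-4,4,5,5-tetramethyl-1,3,2-dioxaborolane should give 2-[2,4,6-tris(benzyloxy)phenyl]-4,4,5,5-tetramethyl-1,3,2-dioxaborolane F4. F4 is joined to a second portion of 3 by Suzuki–Miyaura coupling (Pd(OAc)2, SPhos, K3PO4, toluene/H2O, 100 °C) to give 4.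

**Further compounds**
F0 | step 6 | none | none
F1 | step 4 | 3-bromo-2,2',4,4',6,6'-hexakis(benzyloxy)-1,1'-biphenyl | Brc1c(OCc2ccccc2)cc(OCc2ccccc2)c(-c2c(OCc3ccccc3)cc(OCc3ccccc3)cc2OCc2ccccc2)c1OCc1ccccc1
F2 | step 4 | tert-butyl 2-[2,2',4,4',6,6'-hexakis(benzyloxy)biphenyl-3-yl]acetate | CC(C)(C)OC(=O)Cc1c(OCc2ccccc2)cc(OCc2ccccc2)c(-c2c(OCc3ccccc3)cc(OCc3ccccc3)cc2OCc2ccccc2)c1OCc1ccccc1
F3 | step 4 | tert-butyl 2-[2,2',4,4',6,6'-hexakis(benzyloxy)biphenyl-3-yl]-3,5-dioxohexanoate (racemic, enolisable centre) | CC(=O)CC(=O)C(C(=O)OC(C)(C)C)c1c(OCc2ccccc2)cc(OCc2ccccc2)c(-c2c(OCc3ccccc3)cc(OCc3ccccc3)cc2OCc2ccccc2)c1OCc1ccccc1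
F4 | step 3 | 2-[2,4,6-tris(benzyloxy)phenyl]-4,4,5,5-tetramethyl-1,3,2-dioxaborolane | CC1(C)OB(OC1(C)C)c1c(OCc2ccccc2)cc(OCc2ccccc2)cc1OCc1ccccc1
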